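The route rests on opening the chroman at O1–C2. The target's dihydropyran ring (O1, C2, C3, C4, C4a, C8a) places the phenolic oxygen O1 and the fully substituted C2 exactly where an ortho-(3-methylalk-2-enyl)phenol carries its OH and its trisubstituted alkene. One chiral-acid-catalysed hydroalkoxylation of that E-alkene forms O1–C2, closes the ring and sets the C2 tertiary ether centre. The precursor is a 2-methyl-6-dienyl-hydroquinone whose chain already holds the C8' methyl centre and a C9' pivalate; its remote 4-OH is silylated, so that a single phenol is free. The C9'–C12' hydroxy ketone terminus is then built by dithiane umpolung with prenal.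

Key step: step 12

Assumption: the sense of induction in steps 3 and 12 is assigned from the closest models (Ru–(S)-BINAP on geraniol-type allylic alcohols; confined acids on simple alkenols); should the configuration determined for 4 or 16 be the opposite one, the antipodal ligand or catalyst is used with no other change.

Step 1
Reactants: 1 (2E,6E)-farnesol
Product: 2 (2E,6E)-farnesyl acetate
Conditions: Ac2O, pyridine, DMAP (cat.), CH2Cl2, 0 °C → rt
Reagents that add atoms: acetic anhydride, CC(=O)OC(C)=O
Why: DMAP-catalysed acylation of a primary allylic alcohol; the acetate also deactivates the 2,3-alkene towards the following allylic oxidation.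

Step 2
Reactants: 2 (2E,6E)-farnesyl acetate
Product: 3 (2E,6E,10E)-12-hydroxy-3,7,11-trimethyldodeca-2,6,10-trien-1-yl acetate
Conditions: SeO2 (cat.), t-BuOOH, salicylic acid (cat.), CH2Cl2, rt, stopped at partial conversion
Reagents that add atoms: tert-butyl hydroperoxide, CC(C)(C)OO
Why: Riley-type catalytic SeO2 allylic oxidation (ene reaction, then [2,3]-sigmatropic shift) attacks the most accessible, most electron-rich terminal trisubstituted alkene at its E-methyl group, the 2,3-alkene being deactivated by the acetate.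

Step 3
Reactants: 3 (2E,6E,10E)-12-hydroxy-3,7,11-trimethyldodeca-2,6,10-trien-1-yl acetate
Product: 4 (2E,6E,11S)-12-hydroxy-3,7,11-trimethyldodeca-2,6-dien-1-yl acetate
Conditions: H2 (100 atm), Ru(OAc)2[(S)-BINAP] (cat.), MeOH, rt
Reagents that add atoms: none
Why: Noyori hydroxyl-directed asymmetric hydrogenation reduces only the alkene of the free allylic alcohol (the 6,7-alkene and the allylic acetate alkene cannot bind through an OH) and sets C11 by catalyst control, the (S)-ligand being expected to deliver H2 to the face that gives 11S by the quadrant model valid for geraniol; high pressure suppresses alkene migration.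

Step 4
Reactants: 4 (2E,6E,11S)-12-hydroxy-3,7,11-trimethyldodeca-2,6-dien-1-yl acetate
Product: 5 (2E,6E,11S)-12-pivaloyloxy-3,7,11-trimethyldodeca-2,6-dien-1-yl acetate
Conditions: PivCl, pyridine, DMAP (cat.), CH2Cl2, 0 °C → rt
Reagents that add atoms: pivaloyl chloride, CC(C)(C)C(Cl)=O
Why: Acylation of the primary alcohol; the pivalate is chosen as an acid-stable, non-nucleophilic spectator for the ring closure.

Step 5
Reactants: 5 (2E,6E,11S)-12-pivaloyloxy-3,7,11-trimethyldodeca-2,6-dien-1-yl acetate
Product: 6 (2S,6E,10E)-12-hydroxy-2,6,10-trimethyldodeca-6,10-dien-1-yl pivalate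
Conditions: K2CO3 (cat.), MeOH, 0 °C
Reagents that add atoms: none
Why: Chemoselective base-catalysed transesterification: the unhindered allylic acetate is methanolysed far faster than the hindered pivalate.

Step 6
Reactants: 6 (2S,6E,10E)-12-hydroxy-2,6,10-trimethyldodeca-6,10-dien-1-yl pivalate
Product: 7 (2S,6E,10E)-12-bromo-2,6,10-trimethyldodeca-6,10-dien-1-yl pivalate
Conditions: PBr3 (0.4 equiv), Et2O, −10 → 0 °C; used at once
Reagents that add atoms: phosphorus tribromide, BrP(Br)Br
Why: SN2 bromination of a primary allylic alcohol through its phosphite ester at low temperature, which keeps the E geometry as in the preparation of farnesyl bromide.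

Step 7
Reactants: 8 methylhydroquinone
Product: 9 2-methyl-4-(triisopropylsilyloxy)phenol
Conditions: TIPSCl (1.0 equiv), imidazole, DMF, −20 → 0 °C; chromatography
Reagents that add atoms: chlorotriisopropylsilane, CC(C)[Si](Cl)(C(C)C)C(C)C
Why: Silylation with a bulky chlorosilane discriminates the unhindered 4-OH from the 1-OH flanked by the methyl group; the minor regioisomer and the bis-ether are removed by chromatography.

Step 8
Reactants: 9 2-methyl-4-(triisopropylsilyloxy)phenol
Product: 10 2-bromo-6-methyl-4-(triisopropylsilyloxy)phenol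
Conditions: NBS (1.0 equiv), i-Pr2NH (cat.), CH2Cl2, 0 °C
Reagents that add atoms: N-bromosuccinimide, O=C1CCC(=O)N1Br
Why: Amine-mediated ortho-bromination (electrophilic aromatic substitution) of a para-blocked phenol: C6 is the only open position ortho to the free OH, and the positions next to the bulky silyl ether are less activated and shielded.

Step 9
Reactants: 10 2-bromo-6-methyl-4-(triisopropylsilyloxy)phenol
Product: 11 1-bromo-2-(methoxymethoxy)-3-methyl-5-(triisopropylsilyloxy)benzene
Conditions: MOMCl, i-Pr2NEt, CH2Cl2, 0 °C → rt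
Reagents that add atoms: chloromethyl methyl ether, COCCl
Why: O-Alkylation to the MOM acetal, which masks O1 and later stabilises the ortho-metalated arene by chelation.

Step 10
Reactants: 11 1-bromo-2-(methoxymethoxy)-3-methyl-5-(triisopropylsilyloxy)benzene, 7 (2S,6E,10E)-12-bromo-2,6,10-trimethyldodeca-6,10-dien-1-yl pivalate
Product: 14 2-(methoxymethoxy)-1-methyl-3-[(2E,6E,11S)-3,7,11-trimethyl-12-pivaloyloxydodeca-2,6-dienyl]-5-(triisopropylsilyloxy)benzene, via aryllithium 12 (not isolated), via arylcopper 13 (not isolated)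
Conditions: 11, n-BuLi, THF, −78 °C; CuBr·SMe2, −78 → −40 °C; then 7, −78 → 0 °C
Reagents that add atoms: none
Why: Bromine–lithium exchange, transmetalation to the arylcopper and SN2 allylic substitution at the unhindered α-carbon of the primary allylic bromide; the organocopper tolerates the pivalate and the 2,3-alkene keeps its E geometry.

Step 11
Reactants: 14 2-(methoxymethoxy)-1-methyl-3-[(2E,6E,11S)-3,7,11-trimethyl-12-pivaloyloxydodeca-2,6-dienyl]-5-(triisopropylsilyloxy)benzene
Product: 15 2-methyl-6-[(2E,6E,11S)-3,7,11-trimethyl-12-pivaloyloxydodeca-2,6-dienyl]-4-(triisopropylsilyloxy)phenol (the 4-O-silyl ether of the 2-methyl-6-dienylhydroquinone)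
Conditions: conc. HCl (few equiv), MeOH–THF, rt
Reagents that add atoms: none
Why: Acid-catalysed acetal methanolysis; in methanol the acid is levelled, so the aryl silyl ether, the pivalate and the alkenes are left alone and no premature non-selective ring closure is expected.

Step 12
Reactants: 15 2-methyl-6-[(2E,6E,11S)-3,7,11-trimethyl-12-pivaloyloxydodeca-2,6-dienyl]-4-(triisopropylsilyloxy)phenol
Product: 16 (2S,6E)-2,6-dimethyl-9-[(2R)-2,8-dimethyl-6-(triisopropylsilyloxy)chroman-2-yl]non-6-en-1-yl pivalate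
Conditions: confined chiral imidodiphosphorimidate (IDPi) acid (5 mol%, antipode chosen for 2R), cyclohexane–CHCl3, 4 Å MS, 40 °C
Reagents that add atoms: none
Why: Proposed new method: the confined acid hands its proton to the alkene carbon next to the benzylic CH2 (the future C3) while the free phenolic oxygen, hydrogen-bonded to the catalyst anion, bonds to the methyl-bearing alkene carbon (the future C2) in a concerted but asynchronous anti, Markovnikov addition. The closest known reaction types are the IDPi-catalysed intramolecular hydroalkoxylation of unactivated alkenols with aliphatic hydroxyl groups and the achiral-acid closure of prenylated hydroquinones to chromanols; a phenol adding to one trisubstituted alkene of a diene under such a catalyst has not been shown. The dihydropyran ring closes in the 6-endo-trig mode through the O1–C2 bond, the five-membered alternative being anti-Markovnikov. C2 is set by the catalyst alone, whose chiral pocket binds the phenol and selects one face of the E-alkene, the remote C8' centre having no influence. The step needs selectivity for the proximal over the distal trisubstituted alkene and must avoid cation–alkene bicyclisation: only the proximal alkene lies within reach of a nucleophile, because O4 is silylated and the pivalate is non-nucleophilic, so protonation of the distal alkene is reversible and unproductive. Silyl ether and pivalate are inert to a catalytic acid in a non-nucleophilic medium.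

Step 13
Reactants: 16 (2S,6E)-2,6-dimethyl-9-[(2R)-2,8-dimethyl-6-(triisopropylsilyloxy)chroman-2-yl]non-6-en-1-yl pivalate
Product: 17 (2S,6E)-2,6-dimethyl-9-[(2R)-2,8-dimethyl-6-(triisopropylsilyloxy)chroman-2-yl]non-6-en-1-ol
Conditions: DIBAL-H (2.5 equiv), CH2Cl2, −78 °C; Rochelle salt work-up
Reagents that add atoms: none
Why: Reductive cleavage of the ester by the aluminium hydride; aryl silyl ether, chroman and alkene are inert.

Step 14
Reactants: 17 (2S,6E)-2,6-dimethyl-9-[(2R)-2,8-dimethyl-6-(triisopropylsilyloxy)chroman-2-yl]non-6-en-1-ol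
Product: 18 (2S,6E)-2,6-dimethyl-9-[(2R)-2,8-dimethyl-6-(triisopropylsilyloxy)chroman-2-yl]non-6-enal
Conditions: Dess–Martin periodinane, NaHCO3, CH2Cl2, 0 °C; crude product used at once
Reagents that add atoms: none
Why: Dess–Martin oxidation under buffered, non-basic conditions should give the α-methyl aldehyde without epimerisation at C8', the phenol being protected against the oxidant.

Step 15
Reactants: 18 (2S,6E)-2,6-dimethyl-9-[(2R)-2,8-dimethyl-6-(triisopropylsilyloxy)chroman-2-yl]non-6-enal
Product: 19 2-[(2S,6E)-6-methyl-9-[(2R)-2,8-dimethyl-6-(triisopropylsilyloxy)chroman-2-yl]non-6-en-2-yl]-1,3-dithiane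
Conditions: HS(CH2)3SH, BF3·OEt2, CH2Cl2, −40 → −20 °C
Reagents that add atoms: propane-1,3-dithiol, SCCCS
Why: Lewis-acid-catalysed thioacetalisation is fast at low temperature and non-enolising, so C8' is kept and the tertiary chroman ether and the alkene are not touched.

Step 16
Reactants: 19 2-[(2S,6E)-6-methyl-9-[(2R)-2,8-dimethyl-6-(triisopropylsilyloxy)chroman-2-yl]non-6-en-2-yl]-1,3-dithiane, 20 3-methylbut-2-enal
Product: 22 1-{2-[(2S,6E)-6-methyl-9-[(2R)-2,8-dimethyl-6-(triisopropylsilyloxy)chroman-2-yl]non-6-en-2-yl]-1,3-dithian-2-yl}-3-methylbut-2-en-1-ol (both C10' epimers), via 2-lithio-1,3-dithiane 21 (not isolated)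
Conditions: n-BuLi, THF, −25 °C, 3 h; then 20, −78 °C; NH4Cl
Reagents that add atoms: none
Why: Corey–Seebach umpolung: the lithiated dithiane adds 1,2 to the aldehyde of the β,β-disubstituted enal in THF (contact ion pair, no HMPA); the C10' carbinol forms as an epimer mixture that is corrected in steps 17 and 18.

Step 17
Reactants: 22 1-{2-[(2S,6E)-6-methyl-9-[(2R)-2,8-dimethyl-6-(triisopropylsilyloxy)chroman-2-yl]non-6-en-2-yl]-1,3-dithian-2-yl}-3-methylbut-2-en-1-ol
Product: 23 1-{2-[(2S,6E)-6-methyl-9-[(2R)-2,8-dimethyl-6-(triisopropylsilyloxy)chroman-2-yl]non-6-en-2-yl]-1,3-dithian-2-yl}-3-methylbut-2-en-1-one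
Conditions: (COCl)2, DMSO, CH2Cl2, −78 °C; Et3N, → −20 °C
Reagents that add atoms: none
Why: Swern oxidation of the hindered secondary allylic alcohol; activated DMSO tolerates the thioacetal, and the ketone has no acidic hydrogen on the dithiane side.

Step 18
Reactants: 23 1-{2-[(2S,6E)-6-methyl-9-[(2R)-2,8-dimethyl-6-(triisopropylsilyloxy)chroman-2-yl]non-6-en-2-yl]-1,3-dithian-2-yl}-3-methylbut-2-en-1-one
Product: 24 (1R)-1-{2-[(2S,6E)-6-methyl-9-[(2R)-2,8-dimethyl-6-(triisopropylsilyloxy)chroman-2-yl]non-6-en-2-yl]-1,3-dithian-2-yl}-3-methylbut-2-en-1-ol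
Conditions: (S)-Me-CBS oxazaborolidine, catecholborane, toluene, −60 → −20 °C
Reagents that add atoms: none
Why: Corey–Bakshi–Shibata reduction: the ketone should bind the oxazaborolidine through the lone pair anti to the quaternary dithianyl group (the large substituent), so that the (S)-catalyst delivers hydride to the face giving the 10'R carbinol; catecholborane at low temperature leaves the alkenes alone and reduces 1,2.

Step 19
Reactants: 24 (1R)-1-{2-[(2S,6E)-6-methyl-9-[(2R)-2,8-dimethyl-6-(triisopropylsilyloxy)chroman-2-yl]non-6-en-2-yl]-1,3-dithian-2-yl}-3-methylbut-2-en-1-ol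
Product: 25 (2R)-2-[(3E,8S)-8-{2-[(1R)-1-hydroxy-3-methylbut-2-enyl]-1,3-dithian-2-yl}-4-methylnon-3-enyl]-2,8-dimethylchroman-6-ol
Conditions: TBAF, THF, 0 °C; NH4Cl
Reagents that add atoms: none
Why: Fluoride cleavage of the aryl silyl ether, placed before the ketone is unmasked so that the base-sensitive ketol never meets fluoride.

Step 20
Reactants: 25 (2R)-2-[(3E,8S)-8-{2-[(1R)-1-hydroxy-3-methylbut-2-enyl]-1,3-dithian-2-yl}-4-methylnon-3-enyl]-2,8-dimethylchroman-6-ol
Product: 26 (2R)-2-[(3E,8S,10R)-10-hydroxy-4,8,12-trimethyl-9-oxotrideca-3,11-dienyl]-2,8-dimethylchroman-6-ol (CNP0273237.1)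
Conditions: MeI (excess), CaCO3, MeCN–H2O (9:1), 40 °C, argon, dark
Reagents that add atoms: water, O
Why: Alkylative dithiane hydrolysis (S-methylation, thionium ion, capture by water) under carbonate-buffered, non-oxidising conditions should unveil the C9' ketone without enolisation, so that C8', C10' and the unconjugated ketol survive and the free chromanol is neither oxidised nor methylated.

Compound list
1 | (2E,6E)-farnesol | OC/C=C(\C)CC/C=C(\C)CCC=C(C)C | starting material
2 | (2E,6E)-farnesyl acetate | CC(=O)OC/C=C(\C)CC/C=C(\C)CCC=C(C)C | intermediate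
3 | (2E,6E,10E)-12-hydroxy-3,7,11-trimethyldodeca-2,6,10-trien-1-yl acetate | CC(=O)OC/C=C(\C)CC/C=C(\C)CC/C=C(\C)CO | intermediate
4 | (2E,6E,11S)-12-hydroxy-3,7,11-trimethyldodeca-2,6-dien-1-yl acetate | CC(=O)OC/C=C(\C)CC/C=C(\C)CCC[C@H](C)CO | intermediate
5 | (2E,6E,11S)-12-pivaloyloxy-3,7,11-trimethyldodeca-2,6-dien-1-yl acetate | CC(=O)OC/C=C(\C)CC/C=C(\C)CCC[C@H](C)COC(=O)C(C)(C)C | intermediate
6 | (2S,6E,10E)-12-hydroxy-2,6,10-trimethyldodeca-6,10-dien-1-yl pivalate | OC/C=C(\C)CC/C=C(\C)CCC[C@H](C)COC(=O)C(C)(C)C | intermediate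
7 | (2S,6E,10E)-12-bromo-2,6,10-trimethyldodeca-6,10-dien-1-yl pivalate | BrC/C=C(\C)CC/C=C(\C)CCC[C@H](C)COC(=O)C(C)(C)C | intermediate
8 | methylhydroquinone | Cc1cc(O)ccc1O | starting material
9 | 2-methyl-4-(triisopropylsilyloxy)phenol | Cc1cc(O[Si](C(C)C)(C(C)C)C(C)C)ccc1O | intermediate
10 | 2-bromo-6-methyl-4-(triisopropylsilyloxy)phenol | Cc1cc(O[Si](C(C)C)(C(C)C)C(C)C)cc(Br)c1O | intermediate
11 | 1-bromo-2-(methoxymethoxy)-3-methyl-5-(triisopropylsilyloxy)benzene | COCOc1c(C)cc(O[Si](C(C)C)(C(C)C)C(C)C)cc1Br | intermediate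
12 | aryllithium from 11 (Li in place of Br) | COCOc1c(C)cc(O[Si](C(C)C)(C(C)C)C(C)C)cc1[Li] | intermediate
13 | arylcopper(I) from 12 | COCOc1c(C)cc(O[Si](C(C)C)(C(C)C)C(C)C)cc1[Cu] | intermediate
14 | 2-(methoxymethoxy)-1-methyl-3-[(2E,6E,11S)-3,7,11-trimethyl-12-pivaloyloxydodeca-2,6-dienyl]-5-(triisopropylsilyloxy)benzene | COCOc1c(C)cc(O[Si](C(C)C)(C(C)C)C(C)C)cc1C/C=C(\C)CC/C=C(\C)CCC[C@H](C)COC(=O)C(C)(C)C | intermediate
15 | 2-methyl-6-[(2E,6E,11S)-3,7,11-trimethyl-12-pivaloyloxydodeca-2,6-dienyl]-4-(triisopropylsilyloxy)phenol | Cc1cc(O[Si](C(C)C)(C(C)C)C(C)C)cc(C/C=C(\C)CC/C=C(\C)CCC[C@H](C)COC(=O)C(C)(C)C)c1O | intermediate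
16 | (2S,6E)-2,6-dimethyl-9-[(2R)-2,8-dimethyl-6-(triisopropylsilyloxy)chroman-2-yl]non-6-en-1-yl pivalate | Cc1cc(O[Si](C(C)C)(C(C)C)C(C)C)cc2c1O[C@](C)(CC/C=C(\C)CCC[C@H](C)COC(=O)C(C)(C)C)CC2 | intermediate
17 | (2S,6E)-2,6-dimethyl-9-[(2R)-2,8-dimethyl-6-(triisopropylsilyloxy)chroman-2-yl]non-6-en-1-ol | Cc1cc(O[Si](C(C)C)(C(C)C)C(C)C)cc2c1O[C@](C)(CC/C=C(\C)CCC[C@H](C)CO)CC2 | intermediate
18 | (2S,6E)-2,6-dimethyl-9-[(2R)-2,8-dimethyl-6-(triisopropylsilyloxy)chroman-2-yl]non-6-enal | Cc1cc(O[Si](C(C)C)(C(C)C)C(C)C)cc2c1O[C@](C)(CC/C=C(\C)CCC[C@H](C)C=O)CC2 | intermediate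
19 | 2-[(2S,6E)-6-methyl-9-[(2R)-2,8-dimethyl-6-(triisopropylsilyloxy)chroman-2-yl]non-6-en-2-yl]-1,3-dithiane | Cc1cc(O[Si](C(C)C)(C(C)C)C(C)C)cc2c1O[C@](C)(CC/C=C(\C)CCC[C@H](C)C1SCCCS1)CC2 | intermediate
20 | 3-methylbut-2-enal (prenal) | CC(C)=CC=O | starting material
21 | 2-lithio derivative of dithiane 19 | Cc1cc(O[Si](C(C)C)(C(C)C)C(C)C)cc2c1O[C@](C)(CC/C=C(\C)CCC[C@H](C)C1([Li])SCCCS1)CC2 | intermediate
22 | 1-{2-[(2S,6E)-6-methyl-9-[(2R)-2,8-dimethyl-6-(triisopropylsilyloxy)chroman-2-yl]non-6-en-2-yl]-1,3-dithian-2-yl}-3-methylbut-2-en-1-ol, both C10' epimers | Cc1cc(O[Si](C(C)C)(C(C)C)C(C)C)cc2c1O[C@](C)(CC/C=C(\C)CCC[C@H](C)C1(C(O)C=C(C)C)SCCCS1)CC2 | intermediate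
23 | 1-{2-[(2S,6E)-6-methyl-9-[(2R)-2,8-dimethyl-6-(triisopropylsilyloxy)chroman-2-yl]non-6-en-2-yl]-1,3-dithian-2-yl}-3-methylbut-2-en-1-one | Cc1cc(O[Si](C(C)C)(C(C)C)C(C)C)cc2c1O[C@](C)(CC/C=C(\C)CCC[C@H](C)C1(C(=O)C=C(C)C)SCCCS1)CC2 | intermediate
24 | (1R)-1-{2-[(2S,6E)-6-methyl-9-[(2R)-2,8-dimethyl-6-(triisopropylsilyloxy)chroman-2-yl]non-6-en-2-yl]-1,3-dithian-2-yl}-3-methylbut-2-en-1-ol | Cc1cc(O[Si](C(C)C)(C(C)C)C(C)C)cc2c1O[C@](C)(CC/C=C(\C)CCC[C@H](C)C1([C@H](O)C=C(C)C)SCCCS1)CC2 | intermediate
25 | (2R)-2-[(3E,8S)-8-{2-[(1R)-1-hydroxy-3-methylbut-2-enyl]-1,3-dithian-2-yl}-4-methylnon-3-enyl]-2,8-dimethylchroman-6-ol | Cc1cc(O)cc2c1O[C@](C)(CC/C=C(\C)CCC[C@H](C)C1([C@H](O)C=C(C)C)SCCCS1)CC2 | intermediate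
26 | (2R)-2-[(3E,8S,10R)-10-hydroxy-4,8,12-trimethyl-9-oxotrideca-3,11-dienyl]-2,8-dimethylchroman-6-ol | CC(C)=C[C@@H](O)C(=O)[C@@H](C)CCC/C(C)=C/CC[C@]1(C)CCc2cc(O)cc(C)c2O1 | target

Total step count: 20. Longest linear sequence: 17 steps (steps 1–6 and 10–20, from farnesol); the arene branch (steps 7–9) joins at step 10.

Steps most likely to fail

1. Step 12. Proton transfer may go to the distal alkene and start cation–alkene cyclisation or double-bond migration, and the enantioface discrimination for a phenol nucleophile inside the acid pocket may be insufficient. The fallback uses known chemistry and gives up catalyst control: it sets out from 15, which is closed with an achiral acid (p-TsOH, cat., CH2Cl2, 0 °C → rt), the classical ring closure of prenylated hydroquinones to chromanols. This should give 16 together with its C2 epimer, (2S,6E)-2,6-dimethyl-9-[(2S)-2,8-dimethyl-6-(triisopropylsilyloxy)chroman-2-yl]non-6-en-1-yl pivalate F1. The two are diastereomers because of C8' and are separated by preparative HPLC on a polysaccharide chiral phase; the route is rejoined at 16.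

2. Step 18. Facial selection in the reduction may be poor, because both carbonyl substituents are bulky and the resident C8' centre may oppose the catalyst. The fallback replaces reagent control by separation and recycling: it sets out from 22, whose C10' epimers are diastereomers and are separated on silica. The 10'R epimer is 24, where the route is rejoined. The 10'S epimer, (1S)-1-{2-[(2S,6E)-6-methyl-9-[(2R)-2,8-dimethyl-6-(triisopropylsilyloxy)chroman-2-yl]non-6-en-2-yl]-1,3-dithian-2-yl}-3-methylbut-2-en-1-ol F2, is returned to the mixture 22 by Swern oxidation to 23 and Luche reduction (NaBH4, CeCl3, MeOH), then separated again. The configuration is assigned by Mosher ester analysis.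

3. Step 3. Enantioface discrimination on the 2-methyl allylic alcohol may be incomplete, or the alkene may migrate before reduction; either would leave a C8' epimer that cannot be removed later. The fallback moves the hydrogenation to the carboxylic acid, the substrate class with the best-established selectivity and known sense, and sets out from 3. MnO2 (CH2Cl2) gives the enal (2E,6E,10E)-3,7,11-trimethyl-12-oxododeca-2,6,10-trien-1-yl acetate F3. Pinnick oxidation (NaClO2, NaH2PO4, 2-methylbut-2-ene, t-BuOH–H2O) gives (2E,6E,10E)-12-acetoxy-2,6,10-trimethyldodeca-2,6,10-trienoic acid F4. Carboxylate-directed hydrogenation with Ru(OAc)2(BINAP) (antipode delivering the S acid, H2, MeOH) gives (2S,6E,10E)-12-acetoxy-2,6,10-trimethyldodeca-6,10-dienoic acid F5, whose optical purity can if needed be raised by crystallising a salt with a chiral amine. Activation as the mixed isobutyl carbonic anhydride F6 (i-BuOCOCl, N-methylmorpholine, THF, −15 °C) and reduction with NaBH4 (THF–H2O, 0 °C) leads back to 4.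

Further compounds
F1 | step 12 | (2S,6E)-2,6-dimethyl-9-[(2S)-2,8-dimethyl-6-(triisopropylsilyloxy)chroman-2-yl]non-6-en-1-yl pivalate | Cc1cc(O[Si](C(C)C)(C(C)C)C(C)C)cc2c1O[C@@](C)(CC/C=C(\C)CCC[C@H](C)COC(=O)C(C)(C)C)CC2
F2 | step 18 | (1S)-1-{2-[(2S,6E)-6-methyl-9-[(2R)-2,8-dimethyl-6-(triisopropylsilyloxy)chroman-2-yl]non-6-en-2-yl]-1,3-dithian-2-yl}-3-methylbut-2-en-1-ol | Cc1cc(O[Si](C(C)C)(C(C)C)C(C)C)cc2c1O[C@](C)(CC/C=C(\C)CCC[C@H](C)C1([C@@H](O)C=C(C)C)SCCCS1)CC2
F3 | step 3 | (2E,6E,10E)-3,7,11-trimethyl-12-oxododeca-2,6,10-trien-1-yl acetate | CC(=O)OC/C=C(\C)CC/C=C(\C)CC/C=C(\C)C=O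
F4 | step 3 | (2E,6E,10E)-12-acetoxy-2,6,10-trimethyldodeca-2,6,10-trienoic acid | CC(=O)OC/C=C(\C)CC/C=C(\C)CC/C=C(\C)C(=O)O
F5 | step 3 | (2S,6E,10E)-12-acetoxy-2,6,10-trimethyldodeca-6,10-dienoic acid | CC(=O)OC/C=C(\C)CC/C=C(\C)CCC[C@H](C)C(=O)O
F6 | step 3 | mixed isobutyl carbonic anhydride of F5 | CC(=O)OC/C=C(\C)CC/C=C(\C)CCC[C@H](C)C(=O)OC(=O)OCC(C)C
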